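## Structural features

Broussoflavonol D (34) is an achiral flavonol: a 4H-chromen-4-one (rings A and C) is joined through C2–C1' to benzene ring B, and ring B is fused across C3'–C4' to a 2,2-dimethyl-2H-pyran (ring D). Ring A is a phloroglucinol with three different oxygens: the free C5 hydroxyl (hydrogen-bonded to the C4 carbonyl), the free C7 hydroxyl and the ether oxygen O1 on C8a. C8, which lies between C7 and C8a, carries a 2-methylbut-3-en-2-yl (1,1-dimethylallyl) group through a quaternary carbon, and C6 is unsubstituted. Ring C carries the C3 hydroxyl, and ring B is substituted on five contiguous carbons: C1' (flavone), C2' (prenyl), C3' and C4' (carbon and oxygen of ring D) and C5' (hydroxyl). There is no stereocentre and no stereogenic double bond, so no stereocentres stand next to each other and the problem is one of regiochemistry and functional-group tolerance. The fragile groups are the alkenes (terminal vinyl, trisubstituted prenyl, styrenic chromene), which exclude hydrogenation, electrophilic halogen or oxygen reagents and strong acid, and the flavonol itself, which is air-sensitive as a polyphenoxide. The real difficulty is ring A: the quaternary substituent must go to C8 and not to the electronically equivalent C6, and the three oxygens must be told apart so that C8a–O closes ring C while C5–O and C7–O stay masked. The key step uses this feature: C8–C8a, C6–C7 and C4a–C8a are formed from an alkyne that already carries the quaternary carbon (C8) and a silyloxy group (C7) and from a four-carbon ketene precursor that brings C6, C5 (as allyl ether) and C4a, which leaves C4a as the only open position ortho to the free C8a hydroxyl.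

## Logic of the disconnections

**34 ⇒ 33 ⇒ 32.** The last bonds cut are the two O–Si bonds (C7–O and C5'–O, 34 to 33) and the O–allyl bond (C5–O, 33 to 32). The ring A groups follow from the ring A construction (silyl from the alkyne, allyl from the cyclobutenone), and ring B is given the same silyl group so that one fluoride treatment frees both hydroxyls. The gain is an intermediate without free phenols other than C3–OH. The demand is that both removals avoid acid and leave all alkenes alone, which fluoride and an allyl transfer to zerovalent palladium do.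

**32 ⇒ 29.** The C3–O bond is cut. C3–H is the one position of the pyranone that can be metallated selectively, and adding the oxygen last avoids carrying an α-oxygenated ketone through the ring closure. The chalcone route (Algar–Flynn–Oyamada) is not used in the main line because an alkoxy group on C5 diverts it towards aurones. The gain is a plain flavone, 29. The demand is a nucleophilic, not electrophilic, oxygen source.

**29 ⇒ 27.** The O1–C2 bond is cut, which opens ring C to the o-hydroxyaryl ynone 27. The gain is an acyclic precursor with all carbons in place. The demand is 6-endo and not 5-exo closure.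

**27 ⇒ 26 ⇒ 13 + 23.** After adjusting the oxidation level (27 to 26), the C4–C3 bond between the carbinol carbon and the alkyne is cut. This is the convergent cut: it divides the molecule into the ring A aldehyde 13 and the ring B alkyne 23, of similar size. The demand is that an acetylide adds to an aldehyde with a neighbouring phenol and that the oxidation is chemoselective.

**13 ⇒ 12.** The C4a–C4 bond (formyl group) is cut. C4a is the only free carbon ortho to the C8a hydroxyl of 12, so a phenoxide-directed formylation has one possible outcome. Ortho-iodination for a carbonylative closure was rejected because electrophilic iodine would also attack C6 and the alkenes. The demand is a non-acidic formylation.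

**12 ⇒ 7 + 5.** C8–C8a, C6–C7 and C4a–C8a are cut, which removes ring A. The gain is the largest of the route: a tetrasubstituted benzene with three different oxygens and a quaternary substituent becomes a cyclobutenone 7 and an alkyne 5. The demand is a regioselective union of ketene and alkyne at a temperature the allyl ether tolerates.

**5 ⇒ 2 ⇒ 1 and 7 ⇒ 6.** In 5 the O–Si bond and the alkyne carbon next to the quaternary centre are cut (one-carbon homologation of ester 2, made from acid 1). In 7 the O–allyl bond is cut (exchange on 6). Both lead to commercial materials. The demand is that a hindered, non-enolisable ester accepts the homologation and that the strained ring of 6 survives the exchange.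

**23 ⇒ 21 ⇒ 20.** The terminal alkyne carbon is cut (homologation of aldehyde 21), then the C2'–CH2 bond of the prenyl group (cross-coupling of bromide 20). The formyl group serves twice: it activates the C–Br bond and then becomes the alkyne. The demand is linear, not branched, allyl transfer.

**20 ⇒ 16 ⇒ 15 ⇒ 14.** Ring D is cut at C3'–C and O–CMe2 (propargyl ether rearrangement of 16), then the O–Si bond (16 to 15) and the O–C(propargyl) bond (15 to 14). In 14 the hydroxyl para to the formyl group is the more acidic, which tells the two oxygens apart, and the propargyl ether has only one ortho carbon bearing hydrogen. The demand is site-selective O-alkylation of 14.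

## Other disconnections considered

**Alternative 1:** The cut runs through ring C at C4a–C4, C4–C3 and O1–C2 and leads to 2-iodobenzene-1,3,5-triol A2, carbon monoxide and the ring B alkyne A3. In the forward step zerovalent palladium (from PdCl2(PPh3)2) would insert into the C–I bond of A2, take up CO and couple with A3, and the amine solvent would close the ynone to the 5,7-dihydroxyflavone A1.
- In its favour: three bonds and ring C in one operation, and the symmetry of A2 removes any question of which hydroxyl closes.
- Against it: A1 has neither the C8 quaternary group nor the C3 hydroxyl. The 1,1-dimethylallyl group would have to be put on the finished flavone, in practice by O-prenylation of C7–O and a Claisen shift that can go to C6 as well as to C8, after the two hydroxyls have been differentiated. A2 is an electron-rich iodophenol prone to deiodination, and zerovalent palladium in an amine would strip any allyl ether.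
- Comparison: on step economy for ring C alone this alternative is the better (one step against steps 5, 11, 12 and 13). On mechanism the two are equal, because both close ring C by the same amine-mediated 6-endo event and both use a ring B alkyne of the type of 23. On structure the chosen plan is the better, because ring A arrives with C8 substituted and all three oxygens differentiated.

**Alternative 2:** The cut is in ring D (C3'–C and O4'–CMe2) and leads from the tetra-acetal A4 to the 4'-O-(2-methylbut-3-yn-2-yl) ether A5. In the forward step heating A5 to about 140 °C would cause a [3,3] shift to C3' followed by oxa-6π closure.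
- In its favour: the chromene is made last and need not survive organolithium, palladium or oxidation steps, and this is a point on which it is the better. Its regiochemistry is unambiguous because C5' is oxygenated, which is equal to the chosen plan (step 8 is the same rearrangement).
- Against it: it does not address ring A, so the C8 quaternary group, the main problem, must already be present in A5. The hot step is applied to the most advanced intermediate. Four acetals then need acid at the end, with the chromene and a 1,1-dimethylallyl group next to the freed C7 hydroxyl both present.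
- Comparison: mechanism and step count for ring D are equal (one step either way). The chosen plan performs the rearrangement on a small bromo aldehyde, where failure costs little, and ends without acid. Alternative 2 is linear at the end where the chosen plan is convergent.

**Alternative 3:** The cut is the O1–C8a bond and leads from the flavonol ether A6 to the fluoro diketone A7. In the forward step a carbonate base would form the enolate of A7, whose oxygen on C2 displaces fluoride at C8a. The C7 prenyl ether of A6 is then meant to deliver the C8 group by Claisen rearrangement to A8.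
- In its favour: the C3 oxygen is present before ring closure, which is better than the late C3 hydroxylation of step 14. The closure can give only the six-membered ring, so the aurone question of step 13 does not arise, and this is also the better point.
- Against it: the fluoride is on a ring with two alkoxy donors and is activated only by the ortho carbonyl. The C8 substituent depends on a Claisen shift with two open ortho positions (C6 and C8), carried out with ring D and the 2'-prenyl group present. The fluorinated ring A piece and the α-oxygenated diketone each need their own steps. Acid is needed at the end.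
- Comparison: on structure the chosen plan is the better, since C8 is fixed by construction and not by a selectivity. On mechanism alternative 3 is the safer at ring C and at C3. On step economy the two are probably equal.

Key step: step 4

Remark on the chemistry (assumption): reagent amounts are indicative. Atom-by-atom mapping of the benzannulation confirms the constitution of 5, 7 and 12, so no structure needed correction. The ring B hydroxyl is carried as a triisopropylsilyl ether and not as an acetal, so that the synthesis ends without acid.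

Abbreviations: TIPS = tri(propan-2-yl)silyl; ArA = 2-hydroxy-3-(2-methylbut-3-en-2-yl)-6-(prop-2-enyloxy)-4-(TIPS-oxy)phenyl; ArB = 2,2-dimethyl-5-(3-methylbut-2-en-1-yl)-8-(TIPS-oxy)-2H-chromen-6-yl.

## Route

Step 1
Reactants: 1 2,2-dimethylbut-3-enoic acid
Product: 2 ethyl 2,2-dimethylbut-3-enoate
Conditions: EtI, K2CO3, DMF, rt
Reagents that add atoms: iodoethane, CCI
Why: SN2 O-alkylation of the potassium carboxylate; it avoids the slow acid-catalysed esterification of a neopentyl-type acid and cannot touch the vinyl group.

Step 2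
Reactants: 2 ethyl 2,2-dimethylbut-3-enoate
Product: 5 (3,3-dimethylpent-4-en-1-yn-1-yloxy)tri(propan-2-yl)silane, via lithium dibromoenolate 3 (not isolated), via lithium ynolate 4 (not isolated)
Conditions: CH2Br2, lithium 2,2,6,6-tetramethylpiperidide, THF, −78 °C; 2; LiN(SiMe3)2; n-BuLi, −78 °C → rt; iPr3SiOTf, −78 → 0 °C
Reagents that add atoms: dibromomethane, BrCBr; tri(propan-2-yl)silyl trifluoromethanesulfonate, CC(C)[Si](OS(=O)(=O)C(F)(F)F)(C(C)C)C(C)C
Why: Kowalski ester homologation: LiCHBr2 adds to the non-enolisable ester and the adduct collapses to dibromoenolate 3, after which bromine–lithium exchange triggers 1,2-migration of the tertiary alkyl group to give ynolate 4. The bulky silyl triflate should silylate 4 on oxygen, as is usual for triisopropylsilyl electrophiles, and give the siloxyalkyne.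

Step 3
Reactants: 6 3-ethoxycyclobut-2-en-1-one
Product: 7 3-(prop-2-enyloxy)cyclobut-2-en-1-one
Conditions: allyl alcohol (solvent), pyridinium p-toluenesulfonate (cat.), 40 °C; concentrate and repeat
Reagents that add atoms: prop-2-en-1-ol, C=CCO
Why: Acid-catalysed addition–elimination at C3 of the vinylogous ester (trans-etherification), driven by the excess of allyl alcohol and removal of ethanol. The mild acid and low temperature should keep the strained ring closed.

Step 4
Reactants: 7 3-(prop-2-enyloxy)cyclobut-2-en-1-one; 5 (3,3-dimethylpent-4-en-1-yn-1-yloxy)tri(propan-2-yl)silane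
Product: 12 2-(2-methylbut-3-en-2-yl)-5-(prop-2-enyloxy)-3-[tri(propan-2-yl)silyloxy]phenol, via vinylketene 8 (not isolated), via vinylcyclobutenone 9 (not isolated), via dienylketene 10 (not isolated), via cyclohexadienone 11 (not isolated)
Conditions: 5 (1.3 equiv), toluene, 80 → 110 °C, argon, slow addition of 7
Reagents that add atoms: none
Why: Proposed new method: heating should open 7 by 4π electrocyclic ring opening to the alkoxy vinylketene 8, whose ketene C=C bond adds the electron-rich siloxyalkyne 5 in a [2+2] cycloaddition to give vinylcyclobutenone 9; a second 4π opening gives dienylketene 10, 6π electrocyclisation gives cyclohexadienone 11 and tautomerisation gives phenol 12, so that C8–C8a, C6–C7 and C4a–C8a are formed in one operation. The closest known reaction type is the Danheiser benzannulation of 3-alkyl- and 3-aryl-cyclobutenones with trialkylsiloxyalkynes, which gives resorcinol monosilyl ethers of this pattern; new here is the 3-alkoxy (vinylogous ester) cyclobutenone, whose push–pull stabilisation is expected to raise the temperature of the first ring opening without changing the later pericyclic steps. Ring A is closed by a thermal disrotatory 6π electrocyclisation of the ketene-terminated triene 10, and aromatisation makes the closure irreversible. No stereocentre is created: the stereogenic ring carbon of 9 is transient, and reversible opening of 9 feeds both rotamers of 10 through the one that can cyclise. The step needs regiocontrol in the [2+2] event, and the polarisation of the ynol ether secures it, because the alkyne carbon that bears the 1,1-dimethylallyl group is the nucleophilic terminus and bonds to the ketene carbonyl carbon, which places the quaternary group next to the new hydroxyl and the silyloxy group next to C6. It also needs chemoselectivity among the π bonds: a ketene reacts with an ynol ether far faster than with the isolated vinyl and allyl groups, and 80–110 °C lies below the range in which the allyl vinyl ether of 7 and 8 or the allyl aryl ether of 12 would undergo Claisen rearrangement. A slight excess of 5 and slow addition of 7 keep the ketene concentration low, which should suppress ketene dimerisation and acylation of the hindered phenol 12 by 8.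

Step 5
Reactants: 12 2-(2-methylbut-3-en-2-yl)-5-(prop-2-enyloxy)-3-(TIPS-oxy)phenol
Product: 13 2-hydroxy-3-(2-methylbut-3-en-2-yl)-6-(prop-2-enyloxy)-4-(TIPS-oxy)benzaldehyde
Conditions: MgCl2, Et3N, (CH2O)n, MeCN, 80 °C; cold 1 M HCl
Reagents that add atoms: paraformaldehyde (as formaldehyde), C=O
Why: Magnesium-mediated ortho-formylation (Casnati–Skattebøl): the magnesium phenoxide delivers formaldehyde to the only free ortho carbon, C4a, and a second equivalent of formaldehyde oxidises the benzylic alkoxide to the aldehyde by hydride transfer. The conditions are non-acidic until work-up and should spare the silyl ether, the allyl ether and the 1,1-dimethylallyl group.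

Step 6
Reactants: 14 2-bromo-4,5-dihydroxybenzaldehyde
Product: 15 2-bromo-5-hydroxy-4-[(2-methylbut-3-yn-2-yl)oxy]benzaldehyde
Conditions: 3-chloro-3-methylbut-1-yne (1.1 equiv), DBU (1.1 equiv), CuCl2·2H2O (1 mol%), MeCN, 0 °C
Reagents that add atoms: 3-chloro-3-methylbut-1-yne, C#CC(C)(C)Cl
Why: Copper-catalysed propargylic etherification of a phenol with a tertiary propargylic chloride. One equivalent of base ionises only the more acidic 4-hydroxyl, para to the formyl group, as in the usual 4-O-selective alkylation of 3,4-dihydroxybenzaldehydes.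

Step 7
Reactants: 15 2-bromo-5-hydroxy-4-[(2-methylbut-3-yn-2-yl)oxy]benzaldehyde
Product: 16 2-bromo-4-[(2-methylbut-3-yn-2-yl)oxy]-5-(TIPS-oxy)benzaldehyde
Conditions: iPr3SiCl, imidazole, DMF, rt
Reagents that add atoms: chlorotri(propan-2-yl)silane, CC(C)[Si](Cl)(C(C)C)C(C)C
Why: Standard silylation of the remaining phenol. The triisopropylsilyl group is chosen because it should survive the later heat, base and organolithium steps and leaves together with the ring A silyl ether in the last step.

Step 8
Reactants: 16 2-bromo-4-[(2-methylbut-3-yn-2-yl)oxy]-5-(TIPS-oxy)benzaldehyde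
Product: 20 5-bromo-2,2-dimethyl-8-(TIPS-oxy)-2H-chromene-6-carbaldehyde, via allenyl dienone 17 (not isolated), via allenylphenol 18 (not isolated), via quinone methide 19 (not isolated)
Conditions: xylenes, 140 °C, argon
Reagents that add atoms: none
Why: Aryl propargyl ether Claisen rearrangement: the [3,3] shift to C3, the only ortho carbon bearing hydrogen, gives allenyl dienone 17, which enolises to 18; a 1,5-hydrogen shift gives o-quinone methide 19, and oxa-6π electrocyclisation closes ring D. The gem-dimethyl propargyl ether should rearrange well below the temperature at which the other groups react.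

Step 9
Reactants: 20 5-bromo-2,2-dimethyl-8-(TIPS-oxy)-2H-chromene-6-carbaldehyde
Product: 21 2,2-dimethyl-5-(3-methylbut-2-en-1-yl)-8-(TIPS-oxy)-2H-chromene-6-carbaldehyde
Conditions: tributyl(3-methylbut-2-en-1-yl)stannane (1.5 equiv), Pd(PPh3)4 (5 mol%), DMF, 100 °C
Reagents that add atoms: tributyl(3-methylbut-2-en-1-yl)stannane, CCCC[Sn](CCCC)(CCCC)CC=C(C)C
Why: Stille coupling: the ortho formyl group activates the C–Br bond for oxidative addition to zerovalent palladium, and reductive elimination from the less hindered primary terminus of the prenyl ligand should give the linear prenyl arene. Fluoride-free conditions keep the silyl ether.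

Step 10
Reactants: 21 2,2-dimethyl-5-(3-methylbut-2-en-1-yl)-8-(TIPS-oxy)-2H-chromene-6-carbaldehyde
Product: 23 {[6-ethynyl-2,2-dimethyl-5-(3-methylbut-2-en-1-yl)-2H-chromen-8-yl]oxy}tri(propan-2-yl)silane, via diazoalkene 22 (not isolated)
Conditions: dimethyl (1-diazo-2-oxopropyl)phosphonate (1.5 equiv), K2CO3 (2 equiv), MeOH/THF, 0 °C → rt
Reagents that add atoms: dimethyl (1-diazo-2-oxopropyl)phosphonate, COP(=O)(OC)C(=[N+]=[N-])C(C)=O
Why: Seyferth–Gilbert homologation with the Ohira–Bestmann reagent: a Horner–Wadsworth–Emmons-type olefination gives diazoalkene 22, which loses N2 and undergoes a 1,2-hydrogen shift to the terminal alkyne. The hindered triisopropylsilyl aryl ether, meta to the formyl group, should survive K2CO3 in methanol at room temperature.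

Step 11
Reactants: 13 ArA–CHO (2-hydroxy-3-(2-methylbut-3-en-2-yl)-6-(prop-2-enyloxy)-4-(TIPS-oxy)benzaldehyde); 23 ArB–C≡CH
Product: 26 racemic 1-ArA-3-ArB-prop-2-yn-1-ol, via sodium phenoxide 24 (not isolated), via lithium acetylide 25 (not isolated)
Conditions: 23 (1.5 equiv), n-BuLi (1.45 equiv), THF, −78 °C; then 24 [from 13, NaH (1.05 equiv), THF, 0 °C], −78 → 0 °C; aq. NH4Cl
Reagents that add atoms: none
Why: 1,2-Addition of a lithium acetylide to a salicylaldehyde whose phenol is first converted into its sodium salt, a reaction type well established for unprotected 2-hydroxybenzaldehydes; the excess acetylide is recovered as 23. The new carbinol stereocentre forms as a racemate and is removed in step 12.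

Step 12
Reactants: 26 racemic 1-ArA-3-ArB-prop-2-yn-1-ol
Product: 27 1-ArA-3-ArB-prop-2-yn-1-one
Conditions: activated MnO2 (excess), CH2Cl2, rt
Reagents that add atoms: none
Why: Chemoselective oxidation of a benzylic–propargylic alcohol by activated MnO2. Isolated alkenes, silyl ethers and the hydrogen-bonded phenol should not be affected.

Step 13
Reactants: 27 1-ArA-3-ArB-prop-2-yn-1-one
Product: 29 2-ArB-8-(2-methylbut-3-en-2-yl)-5-(prop-2-enyloxy)-7-(TIPS-oxy)-4H-chromen-4-one, via enaminone 28 (not isolated)
Conditions: Et2NH (3 equiv), DMF, rt → 50 °C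
Reagents that add atoms: none
Why: Conjugate addition of the secondary amine to the ynone gives enaminone 28, and the phenol then displaces the amine at the β-carbon by addition–elimination (6-endo), so that only the six-membered pyranone can form and the 5-exo route to an aurone is closed. The amine is regenerated, and the conditions are too mild to cleave the silyl or allyl ethers.

Step 14
Reactants: 29 2-ArB-8-(2-methylbut-3-en-2-yl)-5-(prop-2-enyloxy)-7-(TIPS-oxy)-4H-chromen-4-one
Product: 32 3-hydroxy-2-ArB-8-(2-methylbut-3-en-2-yl)-5-(prop-2-enyloxy)-7-(TIPS-oxy)-4H-chromen-4-one, via 3-lithioflavone 30 (not isolated), via dimethyl boronate 31 (not isolated)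
Conditions: LiN(iPr)2 (1.5 equiv), THF, −78 °C; B(OMe)3 (3 equiv), −78 → 0 °C; 30% H2O2, aq. NaHCO3, 0 °C
Reagents that add atoms: hydrogen peroxide, OO (trimethyl borate, COB(OC)OC, supplies the boron of intermediate 31 only)
Why: C3–H of a 5,7-dialkoxyflavone is the most acidic site and is removed by the lithium amide at −78 °C; the vinyllithium 30 is trapped as boronate 31, whose C–B bond is oxidised with retention (lithiation–boration–oxidation of flavones). Buffered hydrogen peroxide acts as a nucleophile here and should leave the alkenes alone, which an electrophilic oxidant would not.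

Step 15
Reactants: 32 3-hydroxy-2-ArB-8-(2-methylbut-3-en-2-yl)-5-(prop-2-enyloxy)-7-(TIPS-oxy)-4H-chromen-4-one
Product: 33 3,5-dihydroxy-2-ArB-8-(2-methylbut-3-en-2-yl)-7-(TIPS-oxy)-4H-chromen-4-one
Conditions: Pd(PPh3)4 (5 mol%), morpholine (5 equiv), THF, rt
Reagents that add atoms: none
Why: Tsuji–Trost deallylation: zerovalent palladium ionises the aryl allyl ether, the C5 phenoxide being a good leaving group because of the peri carbonyl, and morpholine traps the π-allyl complex. The prenyl, 1,1-dimethylallyl and chromene alkenes carry no leaving group and should be inert.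

Step 16
Reactants: 33 3,5-dihydroxy-2-ArB-8-(2-methylbut-3-en-2-yl)-7-(TIPS-oxy)-4H-chromen-4-one
Product: 34 broussoflavonol D, 3,5,7-trihydroxy-2-[8-hydroxy-2,2-dimethyl-5-(3-methylbut-2-en-1-yl)-2H-chromen-6-yl]-8-(2-methylbut-3-en-2-yl)-4H-chromen-4-one
Conditions: Bu4NF (2.5 equiv), AcOH (2.5 equiv), THF, 0 °C → rt, argon
Reagents that add atoms: none
Why: Fluoride cleaves both aryl silyl ethers; buffering with acetic acid keeps the flavonol from standing as an air-sensitive polyphenoxide. No strong acid is used, so the C7 hydroxyl should not close onto the 1,1-dimethylallyl group and the chromene should stay intact; the product is achiral, so there is no stereochemistry to set or lose.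

## Compound list

1 | 2,2-dimethylbut-3-enoic acid | C=CC(C)(C)C(=O)O | starting material
2 | ethyl 2,2-dimethylbut-3-enoate | C=CC(C)(C)C(=O)OCC | intermediate
3 | lithium 1,1-dibromo-3,3-dimethylpenta-1,4-dien-2-olate | [Li]OC(=C(Br)Br)C(C)(C)C=C | intermediate (not isolated)
4 | lithium 3,3-dimethylpent-4-en-1-yn-1-olate | [Li]OC#CC(C)(C)C=C | intermediate (not isolated)
5 | (3,3-dimethylpent-4-en-1-yn-1-yloxy)tri(propan-2-yl)silane | C=CC(C)(C)C#CO[Si](C(C)C)(C(C)C)C(C)C | intermediate
6 | 3-ethoxycyclobut-2-en-1-one | CCOC1=CC(=O)C1 | starting material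
7 | 3-(prop-2-enyloxy)cyclobut-2-en-1-one | C=CCOC1=CC(=O)C1 | intermediate
8 | 3-(prop-2-enyloxy)buta-1,3-dien-1-one | C=CCOC(=C)C=C=O | intermediate (not isolated)
9 | 2-(2-methylbut-3-en-2-yl)-4-[1-(prop-2-enyloxy)ethenyl]-3-[tri(propan-2-yl)silyloxy]cyclobut-2-en-1-one (racemic) | O=C1C(C(C)(C)C=C)=C(O[Si](C(C)C)(C(C)C)C(C)C)C1C(=C)OCC=C | intermediate (not isolated)
10 | (3E)-2-(2-methylbut-3-en-2-yl)-5-(prop-2-enyloxy)-3-[tri(propan-2-yl)silyloxy]hexa-1,3,5-trien-1-one | O=C=C(C(C)(C)C=C)/C(O[Si](C(C)C)(C(C)C)C(C)C)=C\C(=C)OCC=C | intermediate (not isolated)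
11 | 2-(2-methylbut-3-en-2-yl)-5-(prop-2-enyloxy)-3-[tri(propan-2-yl)silyloxy]cyclohexa-2,4-dien-1-one | O=C1CC(OCC=C)=CC(O[Si](C(C)C)(C(C)C)C(C)C)=C1C(C)(C)C=C | intermediate (not isolated)
12 | 2-(2-methylbut-3-en-2-yl)-5-(prop-2-enyloxy)-3-[tri(propan-2-yl)silyloxy]phenol | C=CC(C)(C)c1c(O)cc(OCC=C)cc1O[Si](C(C)C)(C(C)C)C(C)C | intermediate
13 | 2-hydroxy-3-(2-methylbut-3-en-2-yl)-6-(prop-2-enyloxy)-4-[tri(propan-2-yl)silyloxy]benzaldehyde | O=Cc1c(O)c(C(C)(C)C=C)c(O[Si](C(C)C)(C(C)C)C(C)C)cc1OCC=C | intermediate
14 | 2-bromo-4,5-dihydroxybenzaldehyde | O=Cc1cc(O)c(O)cc1Br | starting material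
15 | 2-bromo-5-hydroxy-4-[(2-methylbut-3-yn-2-yl)oxy]benzaldehyde | O=Cc1cc(O)c(OC(C)(C)C#C)cc1Br | intermediate
16 | 2-bromo-4-[(2-methylbut-3-yn-2-yl)oxy]-5-[tri(propan-2-yl)silyloxy]benzaldehyde | O=Cc1cc(O[Si](C(C)C)(C(C)C)C(C)C)c(OC(C)(C)C#C)cc1Br | intermediate
17 | 2-bromo-3-(3-methylbuta-1,2-dien-1-yl)-4-oxo-5-[tri(propan-2-yl)silyloxy]cyclohexa-1,5-diene-1-carbaldehyde (racemic) | O=CC1=C(Br)C(C=C=C(C)C)C(=O)C(O[Si](C(C)C)(C(C)C)C(C)C)=C1 | intermediate (not isolated)
18 | 2-bromo-4-hydroxy-3-(3-methylbuta-1,2-dien-1-yl)-5-[tri(propan-2-yl)silyloxy]benzaldehyde | O=Cc1cc(O[Si](C(C)C)(C(C)C)C(C)C)c(O)c(C=C=C(C)C)c1Br | intermediate (not isolated)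
19 | (3E)-2-bromo-3-(3-methylbut-2-en-1-ylidene)-4-oxo-5-[tri(propan-2-yl)silyloxy]cyclohexa-1,5-diene-1-carbaldehyde | O=CC1=C(Br)/C(=C/C=C(C)C)C(=O)C(O[Si](C(C)C)(C(C)C)C(C)C)=C1 | intermediate (not isolated)
20 | 5-bromo-2,2-dimethyl-8-[tri(propan-2-yl)silyloxy]-2H-chromene-6-carbaldehyde | O=Cc1cc(O[Si](C(C)C)(C(C)C)C(C)C)c2OC(C)(C)C=Cc2c1Br | intermediate
21 | 2,2-dimethyl-5-(3-methylbut-2-en-1-yl)-8-[tri(propan-2-yl)silyloxy]-2H-chromene-6-carbaldehyde | O=Cc1cc(O[Si](C(C)C)(C(C)C)C(C)C)c2OC(C)(C)C=Cc2c1CC=C(C)C | intermediate
22 | {[6-(2-diazoethenyl)-2,2-dimethyl-5-(3-methylbut-2-en-1-yl)-2H-chromen-8-yl]oxy}tri(propan-2-yl)silane | [N-]=[N+]=C=Cc1cc(O[Si](C(C)C)(C(C)C)C(C)C)c2OC(C)(C)C=Cc2c1CC=C(C)C | intermediate (not isolated)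
23 | {[6-ethynyl-2,2-dimethyl-5-(3-methylbut-2-en-1-yl)-2H-chromen-8-yl]oxy}tri(propan-2-yl)silane | C#Cc1cc(O[Si](C(C)C)(C(C)C)C(C)C)c2OC(C)(C)C=Cc2c1CC=C(C)C | intermediate
24 | sodium 2-formyl-6-(2-methylbut-3-en-2-yl)-3-(prop-2-enyloxy)-5-[tri(propan-2-yl)silyloxy]phenolate | [Na+].[O-]c1c(C=O)c(OCC=C)cc(O[Si](C(C)C)(C(C)C)C(C)C)c1C(C)(C)C=C | intermediate (not isolated)
25 | lithium acetylide of 23 (ArB–C≡C–Li) | [Li]C#Cc1cc(O[Si](C(C)C)(C(C)C)C(C)C)c2OC(C)(C)C=Cc2c1CC=C(C)C | intermediate (not isolated)
26 | 1-ArA-3-ArB-prop-2-yn-1-ol (racemic) | OC(C#Cc1cc(O[Si](C(C)C)(C(C)C)C(C)C)c2OC(C)(C)C=Cc2c1CC=C(C)C)c1c(O)c(C(C)(C)C=C)c(O[Si](C(C)C)(C(C)C)C(C)C)cc1OCC=C | intermediate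
27 | 1-ArA-3-ArB-prop-2-yn-1-one | O=C(C#Cc1cc(O[Si](C(C)C)(C(C)C)C(C)C)c2OC(C)(C)C=Cc2c1CC=C(C)C)c1c(O)c(C(C)(C)C=C)c(O[Si](C(C)C)(C(C)C)C(C)C)cc1OCC=C | intermediate
28 | 3-(diethylamino)-1-ArA-3-ArB-prop-2-en-1-one (alkene geometry not defined; either isomer closes) | O=C(C=C(N(CC)CC)c1cc(O[Si](C(C)C)(C(C)C)C(C)C)c2OC(C)(C)C=Cc2c1CC=C(C)C)c1c(O)c(C(C)(C)C=C)c(O[Si](C(C)C)(C(C)C)C(C)C)cc1OCC=C | intermediate (not isolated)
29 | 2-ArB-8-(2-methylbut-3-en-2-yl)-5-(prop-2-enyloxy)-7-[tri(propan-2-yl)silyloxy]-4H-chromen-4-one | C=CC(C)(C)c1c(O[Si](C(C)C)(C(C)C)C(C)C)cc(OCC=C)c2c(=O)cc(-c3cc(O[Si](C(C)C)(C(C)C)C(C)C)c4OC(C)(C)C=Cc4c3CC=C(C)C)oc12 | intermediate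
30 | 3-lithio derivative of 29 | C=CC(C)(C)c1c(O[Si](C(C)C)(C(C)C)C(C)C)cc(OCC=C)c2c(=O)c([Li])c(-c3cc(O[Si](C(C)C)(C(C)C)C(C)C)c4OC(C)(C)C=Cc4c3CC=C(C)C)oc12 | intermediate (not isolated)
31 | dimethyl boronate at C3 of 29 | C=CC(C)(C)c1c(O[Si](C(C)C)(C(C)C)C(C)C)cc(OCC=C)c2c(=O)c(B(OC)OC)c(-c3cc(O[Si](C(C)C)(C(C)C)C(C)C)c4OC(C)(C)C=Cc4c3CC=C(C)C)oc12 | intermediate (not isolated)
32 | 3-hydroxy-2-ArB-8-(2-methylbut-3-en-2-yl)-5-(prop-2-enyloxy)-7-[tri(propan-2-yl)silyloxy]-4H-chromen-4-one | C=CC(C)(C)c1c(O[Si](C(C)C)(C(C)C)C(C)C)cc(OCC=C)c2c(=O)c(O)c(-c3cc(O[Si](C(C)C)(C(C)C)C(C)C)c4OC(C)(C)C=Cc4c3CC=C(C)C)oc12 | intermediate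
33 | 3,5-dihydroxy-2-ArB-8-(2-methylbut-3-en-2-yl)-7-[tri(propan-2-yl)silyloxy]-4H-chromen-4-one | C=CC(C)(C)c1c(O[Si](C(C)C)(C(C)C)C(C)C)cc(O)c2c(=O)c(O)c(-c3cc(O[Si](C(C)C)(C(C)C)C(C)C)c4OC(C)(C)C=Cc4c3CC=C(C)C)oc12 | intermediate
34 | broussoflavonol D, 3,5,7-trihydroxy-2-[8-hydroxy-2,2-dimethyl-5-(3-methylbut-2-en-1-yl)-2H-chromen-6-yl]-8-(2-methylbut-3-en-2-yl)-4H-chromen-4-one (achiral) | C=CC(C)(C)c1c(O)cc(O)c2c(=O)c(O)c(-c3cc(O)c4c(c3CC=C(C)C)C=CC(C)(C)O4)oc12 | target

## Step count and least certain steps

Total: 16 steps. Longest linear sequence: 11 steps (steps 6–10, then 11–16, from compound 14). The ring A branch (steps 1, 2, 4, 5) joins at step 11 after 4 steps.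

**Step 4 (key step).** The first ring opening of the push–pull cyclobutenone may be sluggish, and the temperature needed could then bring in Claisen rearrangement of the allyl ethers and oligomerisation of the ketene. Bond formation at the neopentyl-like alkyne carbon may also be slow enough for ketene dimerisation to compete. Irradiation at room temperature to open 7, followed by mild heating, is a first remedy within the same approach.
Fallback (known chemistry; ring A by aromatic Claisen rearrangement): it sets out from none of compounds 1–11 but from commercial benzene-1,3,5-triol F1, and it comes back to the route at compound 12. Mitsunobu mono-etherification of excess F1 (3-methylbut-2-en-1-ol, PPh3, diisopropyl azodicarboxylate) should give 5-[(3-methylbut-2-en-1-yl)oxy]benzene-1,3-diol F2. Heating (N,N-diethylaniline, about 150 °C) should move the prenyl group by [3,3] shift to either of the two equivalent ortho carbons and give 2-(2-methylbut-3-en-2-yl)benzene-1,3,5-triol F3. Mitsunobu allylation of the one hydroxyl not flanked by the quaternary carbon should give 2-(2-methylbut-3-en-2-yl)-5-(prop-2-enyloxy)benzene-1,3-diol F4, and monosilylation of one of its two equivalent hydroxyls (iPr3SiCl, imidazole, 1 equiv) gives 12. The price is two statistical steps and handling of air-sensitive polyphenols.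

**Step 6.** Site selection between the two hydroxyls may be incomplete, or double alkylation may occur, because the copper-catalysed tertiary propargylation is fast relative to proton exchange.
Fallback: it sets out from 14 and comes back at 16. Alkylation with 4-methoxybenzyl chloride (NaHCO3, NaI, DMF, 40 °C), the established way of telling apart the hydroxyls of a 3,4-dihydroxybenzaldehyde, should give 2-bromo-5-hydroxy-4-[(4-methoxyphenyl)methoxy]benzaldehyde F5. Silylation (iPr3SiCl, imidazole) gives 2-bromo-4-[(4-methoxyphenyl)methoxy]-5-[tri(propan-2-yl)silyloxy]benzaldehyde F6. Oxidative debenzylation (2,3-dichloro-5,6-dicyano-1,4-benzoquinone, CH2Cl2/H2O) gives 2-bromo-4-hydroxy-5-[tri(propan-2-yl)silyloxy]benzaldehyde F7. Propargylation of its single free hydroxyl as in step 6, at 0 °C so that the bulky silyl group does not migrate to the neighbouring oxygen, gives 16.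

**Step 9.** Allyl transfer may lose regiocontrol (bond formation at the tertiary terminus), and oxidative addition or transmetalation at the doubly ortho-substituted bromide may be slow, with protodebromination.
Fallback: it sets out from 20 and comes back at 21. Stille coupling with tributyl(prop-2-en-1-yl)stannane (Pd(PPh3)4, DMF), which poses no regiochemical question, should give 2,2-dimethyl-5-(prop-2-en-1-yl)-8-[tri(propan-2-yl)silyloxy]-2H-chromene-6-carbaldehyde F8. Olefin cross-metathesis with 2-methylbut-2-ene (second-generation Grubbs catalyst, CH2Cl2, 40 °C) then turns the allyl into the prenyl group and gives 21. The cis-disubstituted chromene double bond, next to a quaternary carbon, should not take part.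

**Step 11.** Addition may stall because the phenoxide makes the formyl group a poor, vinylogous-carboxylate-like electrophile on an already electron-rich ring.
Fallback: it sets out from 13 and comes back at 27. The phenol is masked as an acetal (NaH, MeOCH2Cl, THF, 0 °C) to give 2-(methoxymethoxy)-3-(2-methylbut-3-en-2-yl)-6-(prop-2-enyloxy)-4-[tri(propan-2-yl)silyloxy]benzaldehyde F9, an ordinary aryl aldehyde that needs only a slight excess of 25. The adduct, racemic 1-[2-(methoxymethoxy)-3-(2-methylbut-3-en-2-yl)-6-(prop-2-enyloxy)-4-(TIPS-oxy)phenyl]-3-ArB-prop-2-yn-1-ol F10, is oxidised (MnO2) to 1-[2-(methoxymethoxy)-3-(2-methylbut-3-en-2-yl)-6-(prop-2-enyloxy)-4-(TIPS-oxy)phenyl]-3-ArB-prop-2-yn-1-one F11. The acetal, ortho to the carbonyl and therefore labile, is removed with catalytic HCl in methanol at 0 °C to give 27. A silyl group in this position would not serve, because it would migrate to the new alkoxide.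

**Step 14.** Deprotonation may compete at the doubly activated CH2 of the 2'-prenyl group or at C6–H, the amide base may open the pyranone, and the peroxide step may cost a silyl group.
Fallback: it sets out from 13 (with 21) and comes back at 32. Addition of MeMgBr (excess) should give 1-[2-hydroxy-3-(2-methylbut-3-en-2-yl)-6-(prop-2-enyloxy)-4-(TIPS-oxy)phenyl]ethan-1-ol F12, and MnO2 gives 1-[2-hydroxy-3-(2-methylbut-3-en-2-yl)-6-(prop-2-enyloxy)-4-(TIPS-oxy)phenyl]ethan-1-one F13. Claisen–Schmidt condensation with 21 (Ba(OH)2, MeOH) gives (2E)-1-ArA-3-ArB-prop-2-en-1-one F14. Algar–Flynn–Oyamada oxidation (H2O2, NaOH, MeOH, 0 °C) closes ring C with the C3 hydroxyl in place and gives 32. The known liability of this reaction, diversion to an aurone when C5 carries an alkoxy group, is why it is the fallback and not the main line. Loss of a silyl group under the alkaline conditions would not matter, because step 16 removes both.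

## Further compounds

F1 | step 4 | benzene-1,3,5-triol | Oc1cc(O)cc(O)c1
F2 | step 4 | 5-[(3-methylbut-2-en-1-yl)oxy]benzene-1,3-diol | CC(C)=CCOc1cc(O)cc(O)c1
F3 | step 4 | 2-(2-methylbut-3-en-2-yl)benzene-1,3,5-triol | C=CC(C)(C)c1c(O)cc(O)cc1O
F4 | step 4 | 2-(2-methylbut-3-en-2-yl)-5-(prop-2-enyloxy)benzene-1,3-diol | C=CC(C)(C)c1c(O)cc(OCC=C)cc1O
F5 | step 6 | 2-bromo-5-hydroxy-4-[(4-methoxyphenyl)methoxy]benzaldehyde | O=Cc1cc(O)c(OCc2ccc(OC)cc2)cc1Br
F6 | step 6 | 2-bromo-4-[(4-methoxyphenyl)methoxy]-5-[tri(propan-2-yl)silyloxy]benzaldehyde | O=Cc1cc(O[Si](C(C)C)(C(C)C)C(C)C)c(OCc2ccc(OC)cc2)cc1Br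
F7 | step 6 | 2-bromo-4-hydroxy-5-[tri(propan-2-yl)silyloxy]benzaldehyde | O=Cc1cc(O[Si](C(C)C)(C(C)C)C(C)C)c(O)cc1Br
F8 | step 9 | 2,2-dimethyl-5-(prop-2-en-1-yl)-8-[tri(propan-2-yl)silyloxy]-2H-chromene-6-carbaldehyde | O=Cc1cc(O[Si](C(C)C)(C(C)C)C(C)C)c2OC(C)(C)C=Cc2c1CC=C
F9 | step 11 | 2-(methoxymethoxy)-3-(2-methylbut-3-en-2-yl)-6-(prop-2-enyloxy)-4-[tri(propan-2-yl)silyloxy]benzaldehyde | O=Cc1c(OCOC)c(C(C)(C)C=C)c(O[Si](C(C)C)(C(C)C)C(C)C)cc1OCC=C
F10 | step 11 | 1-[2-(methoxymethoxy)-3-(2-methylbut-3-en-2-yl)-6-(prop-2-enyloxy)-4-[tri(propan-2-yl)silyloxy]phenyl]-3-ArB-prop-2-yn-1-ol (racemic) | OC(C#Cc1cc(O[Si](C(C)C)(C(C)C)C(C)C)c2OC(C)(C)C=Cc2c1CC=C(C)C)c1c(OCOC)c(C(C)(C)C=C)c(O[Si](C(C)C)(C(C)C)C(C)C)cc1OCC=C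
F11 | step 11 | 1-[2-(methoxymethoxy)-3-(2-methylbut-3-en-2-yl)-6-(prop-2-enyloxy)-4-[tri(propan-2-yl)silyloxy]phenyl]-3-ArB-prop-2-yn-1-one | O=C(C#Cc1cc(O[Si](C(C)C)(C(C)C)C(C)C)c2OC(C)(C)C=Cc2c1CC=C(C)C)c1c(OCOC)c(C(C)(C)C=C)c(O[Si](C(C)C)(C(C)C)C(C)C)cc1OCC=C
F12 | step 14 | 1-[2-hydroxy-3-(2-methylbut-3-en-2-yl)-6-(prop-2-enyloxy)-4-[tri(propan-2-yl)silyloxy]phenyl]ethan-1-ol (racemic) | CC(O)c1c(O)c(C(C)(C)C=C)c(O[Si](C(C)C)(C(C)C)C(C)C)cc1OCC=C
F13 | step 14 | 1-[2-hydroxy-3-(2-methylbut-3-en-2-yl)-6-(prop-2-enyloxy)-4-[tri(propan-2-yl)silyloxy]phenyl]ethan-1-one | CC(=O)c1c(O)c(C(C)(C)C=C)c(O[Si](C(C)C)(C(C)C)C(C)C)cc1OCC=C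
F14 | step 14 | (2E)-1-ArA-3-ArB-prop-2-en-1-one | O=C(/C=C/c1cc(O[Si](C(C)C)(C(C)C)C(C)C)c2OC(C)(C)C=Cc2c1CC=C(C)C)c1c(O)c(C(C)(C)C=C)c(O[Si](C(C)C)(C(C)C)C(C)C)cc1OCC=C
A1 | alternative 1 | 5,7-dihydroxy-2-[8-(methoxymethoxy)-2,2-dimethyl-5-(3-methylbut-2-enyl)-2H-chromen-6-yl]chromen-4-one | O=c1cc(-c2cc(OCOC)c3OC(C)(C)C=Cc3c2CC=C(C)C)oc2cc(O)cc(O)c12
A2 | alternative 1 | 2-iodobenzene-1,3,5-triol | Oc1cc(O)c(I)c(O)c1
A3 | alternative 1 | 6-ethynyl-8-(methoxymethoxy)-2,2-dimethyl-5-(3-methylbut-2-enyl)-2H-chromene | C#Cc1cc(OCOC)c2OC(C)(C)C=Cc2c1CC=C(C)C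
A4 | alternative 2 | 3,5,7-tris(methoxymethoxy)-2-[8-(methoxymethoxy)-2,2-dimethyl-5-(3-methylbut-2-enyl)-2H-chromen-6-yl]-8-(2-methylbut-3-en-2-yl)chromen-4-one | C=CC(C)(C)c1c(OCOC)cc(OCOC)c2c(=O)c(OCOC)c(-c3cc(OCOC)c4OC(C)(C)C=Cc4c3CC=C(C)C)oc12
A5 | alternative 2 | 3,5,7-tris(methoxymethoxy)-2-[5-(methoxymethoxy)-4-(2-methylbut-3-yn-2-yloxy)-2-(3-methylbut-2-enyl)phenyl]-8-(2-methylbut-3-en-2-yl)chromen-4-one | C=CC(C)(C)c1c(OCOC)cc(OCOC)c2c(=O)c(OCOC)c(-c3cc(OCOC)c(OC(C)(C)C#C)cc3CC=C(C)C)oc12
A6 | alternative 3 | 3,5-bis(methoxymethoxy)-2-[8-(methoxymethoxy)-2,2-dimethyl-5-(3-methylbut-2-enyl)-2H-chromen-6-yl]-7-(3-methylbut-2-enyloxy)chromen-4-one | COCOc1cc(OCC=C(C)C)cc2oc(-c3cc(OCOC)c4OC(C)(C)C=Cc4c3CC=C(C)C)c(OCOC)c(=O)c12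
A7 | alternative 3 | 1-[2-fluoro-6-(methoxymethoxy)-4-(3-methylbut-2-enyloxy)phenyl]-2-(methoxymethoxy)-3-[8-(methoxymethoxy)-2,2-dimethyl-5-(3-methylbut-2-enyl)-2H-chromen-6-yl]propane-1,3-dione (racemic, enolisable) | COCOc1cc(OCC=C(C)C)cc(F)c1C(=O)C(OCOC)C(=O)c1cc(OCOC)c2OC(C)(C)C=Cc2c1CC=C(C)C
A8 | alternative 3 | 7-hydroxy-3,5-bis(methoxymethoxy)-2-[8-(methoxymethoxy)-2,2-dimethyl-5-(3-methylbut-2-enyl)-2H-chromen-6-yl]-8-(2-methylbut-3-en-2-yl)chromen-4-one | C=CC(C)(C)c1c(O)cc(OCOC)c2c(=O)c(OCOC)c(-c3cc(OCOC)c4OC(C)(C)C=Cc4c3CC=C(C)C)oc12
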